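All runs stem from a simulated flask for an exercise, noise included.

**The decision.** The initiator is where this choice starts: you can charge the next flask like Tuesday's, with 0.600 mM of transfer agent, or like Thursday's, with 1.20 mM, and the length you get is monomer in chains divided by chains begun.

the same everywhere: free monomer 20 mM (fed, over 25 h); initiator 0.13 mM
- birch: transfer agent 0.53 mM; protic impurity 4 mM; run made earlier
- cedar: transfer agent 0.73 mM; protic impurity 4 mM; run made earlier
- Tuesday's: transfer agent 0.600 mM; protic impurity 4.00 mM; time 25 h
- Thursday's: transfer agent 1.20 mM; protic impurity 4.00 mM; time 25 h

| run | time / h | monomer in chains / % |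
|---|---|---|
| birch | 1.33 | 0 |
| birch | 2.50 | 0 |
| birch | 4.00 | 2.9 |
| birch | 6.00 | 1.4 |
| birch | 10.0 | 2.8 |
| birch | 20.0 | 13.0 |
| cedar | 1.33 | 0 |
| cedar | 2.50 | 1.3 |
| cedar | 4.00 | 0.9 |
| cedar | 6.00 | 0 |
| cedar | 10.0 | 2.1 |
| cedar | 20.0 | 8.2 |

(readings scatter by 1 percentage point)

* which of the two ends with the longer chains by the average number of monomer units in a chain (chains begun, living or dead) ("neither" if they lie within 10 %) (Tuesday's / Thursday's / neither)
* average number of monomer units in a chain (chains begun, living or dead) at the end, Tuesday's
* average number of monomer units in a chain (chains begun, living or dead) at the end, Thursday's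

- the average divides the monomer in chains by the number of chains begun, living and dead together
- the earlier runs do not show the number of chains; that part of a forecast is a guess
- percentages count the whole charge, also what has not yet gone in

**Ceiling length.** The earlier runs do not show the chains, so I guess that each initiator begins one chain and the transfer agent begins none, which puts chains begun at c(initiator) = 0.13 mM in both flasks. The whole charge over that count, 154, is the ceiling length, the number-average degree of polymerisation with the entire charge in chains. A flask's length is then this ceiling times the fraction of the charge in chains.

**The order.** That fraction follows c(transfer agent). At 20.0 h the birch run read 13.0 % with 0.53 mM and the cedar run read 8.2 % with 0.73 mM, so the reading falls as c(transfer agent) to the power 1.44, a figure left loose by the scatter of 1 percentage point. Scaling the birch reading gives 10.9 % for Tuesday's and 4.01 % for Thursday's, the second lying beyond both runs. These are estimates for 20.0 h, not bounds, because they rest on one scattered reading, a loose power and a guessed count of chains, and with the ceiling they make lengths of about 16.7 and 6.17. Both flasks share one ceiling, so Tuesday's comes out longer by a factor of 2.71, well past the margin of 10 %, and I would charge Tuesday's.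

**The outcome.** The forecast also picks Tuesday's, but with lengths of 7 and 2.5, shorter than my estimates, on the assumption that “part of the agent starts chains”. The flasks end at 17.5 for Tuesday's and 7.21 for Thursday's, so Tuesday's is the longer.

    living end + transfer agent → dead chain (kL = 370 L mol⁻¹ h⁻¹)
    free monomer + initiator → living end + monomer in chains (k = 120 L mol⁻¹ h⁻¹)
    protic impurity + free monomer → quenched substrate (k = 87.0 L mol⁻¹ h⁻¹)
    free monomer + living end → monomer in chains + living end, rate k4*[living end]*[free monomer] (k = 780 L mol⁻¹ h⁻¹)

**Neighbour flask.** In Tuesday's, living end plus dead chain come to 0.130 mM at 25.0 h, and 11.4 % of the charge stands in chains, which the ceiling turns into 17.6. A neighbour of Tuesday's charged with 0.52 mM of initiator has its ceiling cut to a quarter, at 38.5. That neighbour ends with living end plus dead chain at 0.520 mM and 46.3 % of its charge in chains, so the ceiling gives 17.8, and its average length stands at 17.8.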